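| flask | solid first end groups | second end groups | temperature | remark | time |
|---|---|---|---|---|---|
| red | 0.036 M | 0.102 M | 2 °C | run made earlier |  |
| grey | 0.16 M | 0.102 M | 19 °C | run made earlier |  |
| ochre | 0.10 M | 0.048 M | 2 °C | run made earlier |  |
| midnight | 0.030 M | 0.0250 M | 25 °C |  | 4.0 min |
| autumn | 0.050 M | 0.0250 M | 25 °C |  | 4.0 min |
| winter | 0.10 M | 0.102 M | 25 °C |  | 4.0 min |
| noon | 0.10 M | 0.102 M | −5 °C |  | 4.0 min |

- red (time / min: links / %, solid first end groups / %): 1.00: 3.1, 89.9; 1.50: 5.8, 86.4; 2.00: 8.6, 83.0; 3.00: 14.7, 76.1; 5.00: 27.2, 63.4; 8.00: 45.6, 44.9; 12.0: 68.0, 21.9
- grey (time / min: links / %, solid first end groups / %): 0.200: 0.3, 99.0; 0.667: 1.3, 97.4; 1.00: 2.5, 97.8; 1.50: 2.7, 96.4; 2.50: 5.7, 93.7; 3.00: 6.9, 92.4; 4.00: 9.4, 90.0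
- ochre (time / min: links / %, solid first end groups / %): 2.50: 1.9, 93.3; 5.00: 6.1, 90.3; 8.00: 9.5, 85.9; 10.0: 12.0, 83.3; 12.0: 14.5, 81.0

(readings scatter by 0.3 percentage points)

- as a solid, counted per litre of solution: solid first end groups
- steps under discussion: first end groups + second end groups <-> links + released group; solid first end groups <-> first end groups
- at the start none of the solid first end groups is in solution
- what has only dissolved of solid first end groups counts as not reacted

- the flasks put in order of amount of links, in percent of the solid first end groups charged, best first, at 4.0 min (midnight / autumn / winter / noon)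
- the amount of links, in percent of the solid first end groups charged of the flask you put first, at 4.0 min
- the amount of links, in percent of the solid first end groups charged of the flask you put last, at 4.0 min

I started from amounts. In red, from 5.00 min to 8.00 min, a mean 9.45% of the charge was neither links nor solid, so it was dissolved first end groups. Links grew meanwhile by 0.0613 min⁻¹ of the charge. Dissolved amount over link rate gave a lifetime. As a half-life, scaled to the full charge of second end groups, it was 0.931 min at 2 °C. The step is pseudo-first-order while second end groups stay near their charge.

Grey, from 2.50 min on, held 0.633% dissolved and gained 0.0247 min⁻¹. That made the half-life 0.157 min at 19 °C. I took its logarithm as straight in temperature. For noon this gave 1.93 min, the link half-life: the time in which the link step halves dissolved first end groups at full second end groups.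

Next came supply. I assumed it falls linearly with the dissolved amount and ignores temperature. Red and grey then gave two points. Filling relaxes at 0.728 min⁻¹, and an empty solution receives 0.0468 min⁻¹ of noon's charge. Noon's link half-life was longer than the filling half-life, 0.952 min. Supply balanced against use gave noon 4.78% links.

Supply times time gave totals of 62.5% for midnight, 37.5% for autumn and 18.7% for winter, and I ordered the flasks so, with noon last. Midnight's total equals 74.9% of its second end groups, and I committed no top.

The weak link was grey's dissolved amount, a difference of readings. Moving its mean by its scatter put noon's half-life between 1.69 min and 2.37 min.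

The forecast gave midnight > autumn > winter > noon, top 31% and low 4.5%, holding that “Noon is reaction-limited”.

The flasks gave midnight > autumn > winter > noon, top 30.9% and low 4.88%.

    first end groups + second end groups ⇌ links + released group (K = 45.0, k = 0.847 M⁻¹ s⁻¹, Ea = 58.0 kJ mol⁻¹, ΔH = −9.00 kJ mol⁻¹)
    solid first end groups ⇌ first end groups, rate k2*(cs2 - [first end groups]) while solid is left; crystals form when [first end groups] > cs2 (solubility = 6.10 mM, k = 0.0135 s⁻¹)
    (constants at 25 °C)

At 4.00 min, noon held 4.17% first end groups, made 1.04 times as fast as they were used up, each step taken net. Supply and use stood near balance, and the time held 2.07 of my link half-lives. For noon read at 1.0 min, the same half-life and supply gave 0.603% links. That flask held 0.651% links.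

The numbers in the tables were computed for an exercise, noise included.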